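**Plan** (locants follow the furo[3,4-c]furan core: C1 carries the ring that ends as the free phenol, C4 the prenyloxyaryl ring; C3a and C6a are the fusion carbons)
- Retrosynthesis cuts, in order: the phenol O–Si bond; the C4–O5 ether bond and the C4–aryl bond (back to a bicyclic lactol, then a γ-lactone with C4 as carbonyl); the lactone C4–O5 bond together with a return of C4 into the ring between C3a and C6a (a ketene traced back to a 5-diazo-tetrahydropyran-4-one); the C6a–C6 bond; and the C1–C6a and O2–C3 bonds of a hetero-Diels–Alder pyranone.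
- Enabling feature: on the tetrahydrofuran C1–O2–C3–C3a–C6a, C4 hangs from C3a at a level that can be a carbonyl, and the C6–O5 arm on the neighbouring C6a can capture it. A ring carbonyl between C3a and C6a of a six-membered oxacycle is therefore latent in this ring.
- Forward: the pyranone ring is made first from the vanillin aldehyde and Danishefsky's diene. It is contracted to the tetrahydrofuran while the second five-membered ring closes as a lactone. That lactone is opened at the lactol level by the aryl Grignard reagent and re-closed as the second tetrahydrofuran.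
- Stereochemistry: C1 is set by the chiral titanium catalyst; C6a by enolate attack anti to the neighbouring aryl group; C3a by the enforced cis ring fusion when the ketene lactonises; C4 by exo-selective closure onto a benzylic cation.

Key step: step 6

Assumption: the (R)-BINOL–Ti(OiPr)4 catalyst is taken to direct the diene to the Re face of the aryl aldehyde, as in related titanium–BINOL carbonyl additions; should the sense prove opposite, (S)-BINOL is used with no other change.

**Step 1**
Reactants: 1 vanillin
Product: 2 3-methoxy-4-(triisopropylsilyloxy)benzaldehyde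
Conditions: iPr3SiCl, imidazole, DMF, rt
Reagents that add atoms: chlorotriisopropylsilane CC(C)[Si](Cl)(C(C)C)C(C)C
Why: Imidazole-promoted silylation of a phenol; the bulky silyl ether should survive the base, hydride, Grignard and mild acid steps, lowers the donor strength of this ring, and is removed by fluoride at the end.

**Step 2**
Reactants: 2 3-methoxy-4-(triisopropylsilyloxy)benzaldehyde; 3 Danishefsky's diene
Product: 5 (R)-2-[3-methoxy-4-(triisopropylsilyloxy)phenyl]-2,3-dihydro-4H-pyran-4-one, via Mukaiyama aldol adduct 4 (not isolated)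
Conditions: (R)-BINOL (20 mol %), Ti(OiPr)4 (10 mol %), CF3CO2H (cat.), 4 Å MS, Et2O, −20 °C; then CF3CO2H, CH2Cl2, 0 °C
Reagents that add atoms: none
Why: Catalytic asymmetric hetero-Diels–Alder reaction run as a BINOL–titanium Mukaiyama aldol followed by acid cyclisation (oxa-Michael addition, loss of methanol); the chiral titanium complex blocks one face of the bound aldehyde so that the diene terminus should add to the Re face and set C2 as R.

**Step 3**
Reactants: 5 (R)-2-[3-methoxy-4-(triisopropylsilyloxy)phenyl]-2,3-dihydro-4H-pyran-4-one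
Product: 7 (2R,3S)-2-[3-methoxy-4-(triisopropylsilyloxy)phenyl]-3-[(triethylsilyloxy)methyl]-2,3-dihydro-4H-pyran-4-one, via lithium alkoxide 6 (not isolated)
Conditions: LiN(iPr)2, THF, −78 °C; CH2O (monomeric, in THF), −78 °C; then Et3SiCl, −78 → −20 °C
Reagents that add atoms: formaldehyde C=O; chlorotriethylsilane CC[Si](Cl)(CC)CC
Why: Kinetic α'-deprotonation of the vinylogous ester (C3 is its only enolisable position) and aldol addition to formaldehyde anti to the adjacent aryl group should give the 2,3-trans product, which is also the thermodynamic isomer; silylation of the alkoxide in the same flask prevents retro-aldol loss and dehydration.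

**Step 4**
Reactants: 7 (2R,3S)-2-[3-methoxy-4-(triisopropylsilyloxy)phenyl]-3-[(triethylsilyloxy)methyl]-2,3-dihydro-4H-pyran-4-one
Product: 10 (2R,3S)-5-diazo-2-[3-methoxy-4-(triisopropylsilyloxy)phenyl]-3-[(triethylsilyloxy)methyl]tetrahydro-4H-pyran-4-one, via lithium enolate 8 (not isolated), via trifluoroacetyl ketone 9 (not isolated)
Conditions: LiBH(sBu)3, THF, −78 °C; CF3CO2CH2CF3, −78 °C; aq NH4Cl; then MsN3, Et3N, H2O (1 equiv), MeCN, rt
Reagents that add atoms: methanesulfonyl azide CS(=O)(=O)N=[N+]=[N-]
Why: Conjugate hydride addition to the β-alkoxy enone gives the enolate only across C4–C5; C-trifluoroacetylation and detrifluoroacetylative (Regitz-type) diazo transfer therefore place the diazo group at C5 alone, leaving C2 and C3 untouched.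

**Step 5**
Reactants: 10 (2R,3S)-5-diazo-2-[3-methoxy-4-(triisopropylsilyloxy)phenyl]-3-[(triethylsilyloxy)methyl]tetrahydro-4H-pyran-4-one
Product: 11 (2R,3S)-5-diazo-3-(hydroxymethyl)-2-[3-methoxy-4-(triisopropylsilyloxy)phenyl]tetrahydro-4H-pyran-4-one
Conditions: PPTS (cat.), MeOH, 0 °C
Reagents that add atoms: none
Why: Mild acid methanolysis of a primary triethylsilyl ether; the aryl triisopropylsilyl ether and the disubstituted α-diazo ketone should tolerate pyridinium tosylate.

**Step 6**
Reactants: 11 (2R,3S)-5-diazo-3-(hydroxymethyl)-2-[3-methoxy-4-(triisopropylsilyloxy)phenyl]tetrahydro-4H-pyran-4-one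
Product: 13 (3aS,4R,6aS)-4-[3-methoxy-4-(triisopropylsilyloxy)phenyl]tetrahydro-1H,3H-furo[3,4-c]furan-1-one, via ketene 12 (not isolated)
Conditions: hν (365 nm), THF (0.01 M), 20 °C
Reagents that add atoms: none
Why: Photoexcitation of the cyclic diazo ketone, locked s-cis, expels N2 with a concerted 1,2-shift of the hydroxymethyl-bearing ring carbon from the carbonyl carbon to the diazo carbon with retention, so the six-membered ring contracts to the tetrahydrofuran and the former ring carbonyl is extruded as a ketene on the ring; the neighbouring hydroxymethyl group then adds to the ketene and the enol tautomerises to the γ-lactone. The closest known reaction type is the photochemical Wolff ring contraction of cyclic α-diazo ketones with intramolecular capture of the ketene by an alcohol. The tetrahydrofuran arises by ring contraction (one carbon fewer) and the lactone by 5-exo-dig attack of the hydroxyl oxygen on the ketene carbonyl carbon. The one new stereocentre, the fusion carbon α to the lactone carbonyl, is set by protonation of the lactone enol on the convex face, because only the cis-fused 3,7-dioxabicyclo[3.3.0]octanone is accessible and this centre remains epimerisable toward it; the aryl-bearing carbon and the migrating carbon keep their configurations. The step needs the Wolff shift to win over a 1,2-hydride shift from the adjacent OCH2 group and over O–H insertion, which the concerted photochemical pathway of the s-cis diazo ketone and the equatorial hydroxymethyl group (unable to reach the diazo carbon) should secure, while high dilution suppresses intermolecular ketene capture.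

**Step 7**
Reactants: 13 (3aS,4R,6aS)-4-[3-methoxy-4-(triisopropylsilyloxy)phenyl]tetrahydro-1H,3H-furo[3,4-c]furan-1-one
Product: 14 (1RS,3aS,4R,6aS)-4-[3-methoxy-4-(triisopropylsilyloxy)phenyl]tetrahydro-1H,3H-furo[3,4-c]furan-1-ol
Conditions: iBu2AlH, CH2Cl2, −78 °C; Rochelle salt work-up
Reagents that add atoms: none
Why: Partial reduction of a γ-lactone at low temperature stops at the aluminium lactolate; no existing stereocentre is touched and the anomeric mixture is irrelevant.

**Step 8**
Reactants: 15 4-bromo-2-methoxyphenol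
Product: 16 4-bromo-2-methoxy-1-(3-methylbut-2-enyloxy)benzene
Conditions: prenyl bromide, K2CO3, acetone, 50 °C
Reagents that add atoms: 1-bromo-3-methylbut-2-ene CC(C)=CCBr
Why: Williamson etherification of a phenoxide with a primary allylic bromide (SN2 at the unhindered terminus).

**Step 9**
Reactants: 14 (1RS,3aS,4R,6aS)-4-[3-methoxy-4-(triisopropylsilyloxy)phenyl]tetrahydro-1H,3H-furo[3,4-c]furan-1-ol; 16 4-bromo-2-methoxy-1-(3-methylbut-2-enyloxy)benzene
Product: 18 (2R,3S,4S)-4-{(RS)-hydroxy[3-methoxy-4-(3-methylbut-2-enyloxy)phenyl]methyl}-3-(hydroxymethyl)-2-[3-methoxy-4-(triisopropylsilyloxy)phenyl]tetrahydrofuran, via arylmagnesium bromide 17 (not isolated)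
Conditions: 16, Mg, THF, 40 °C; then 14 (17 in 3-fold excess), THF, 0 °C → rt; aq NH4Cl
Reagents that add atoms: none
Why: Grignard addition to a lactol: the first equivalent deprotonates and opens the lactol to the hydroxy aldehyde and the second adds to the aldehyde; the carbinol configuration is not controlled and need not be, because the next step passes through the planar benzylic cation.

**Step 10**
Reactants: 18 (2R,3S,4S)-4-{(RS)-hydroxy[3-methoxy-4-(3-methylbut-2-enyloxy)phenyl]methyl}-3-(hydroxymethyl)-2-[3-methoxy-4-(triisopropylsilyloxy)phenyl]tetrahydrofuran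
Product: 19 (1R,3aS,4R,6aS)-1-[3-methoxy-4-(triisopropylsilyloxy)phenyl]-4-[3-methoxy-4-(3-methylbut-2-enyloxy)phenyl]tetrahydro-1H,3H-furo[3,4-c]furan
Conditions: camphorsulfonic acid (10 mol %), CH2Cl2, 0 °C, short reaction time
Reagents that add atoms: none
Why: Acid ionises the p-alkoxybenzylic alcohol to a quinone-methide-like cation that the primary hydroxyl captures by 5-exo-trig closure (SN1 cyclodehydration, as in furofuran lignan synthesis); both carbinol epimers converge and the aryl group should take the exo position at C4 to avoid the C3 methylene on the concave face, while the less electron-rich silyloxyaryl ether at C1 should stay closed.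

**Step 11**
Reactants: 19 (1R,3aS,4R,6aS)-1-[3-methoxy-4-(triisopropylsilyloxy)phenyl]-4-[3-methoxy-4-(3-methylbut-2-enyloxy)phenyl]tetrahydro-1H,3H-furo[3,4-c]furan
Product: 20 4-{(1R,3aS,4R,6aS)-4-[3-methoxy-4-(3-methylbut-2-enyloxy)phenyl]tetrahydro-1H,3H-furo[3,4-c]furan-1-yl}-2-methoxyphenol
Conditions: Bu4NF, THF, 0 °C; aq NH4Cl
Reagents that add atoms: none
Why: Fluoride cleavage of an aryl silyl ether; the prenyl ether and the furofuran benzylic ethers are inert to these conditions.

**Compound list**
1 | vanillin | COc1cc(C=O)ccc1O | starting material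
2 | 3-methoxy-4-(triisopropylsilyloxy)benzaldehyde | COc1cc(C=O)ccc1O[Si](C(C)C)(C(C)C)C(C)C | intermediate
3 | Danishefsky's diene, (E)-1-methoxy-3-(trimethylsilyloxy)buta-1,3-diene | CO/C=C/C(=C)O[Si](C)(C)C | starting material
4 | (R,E)-1-methoxy-5-[3-methoxy-4-(triisopropylsilyloxy)phenyl]-5-(trimethylsilyloxy)pent-1-en-3-one (not isolated) | CO/C=C/C(=O)C[C@@H](O[Si](C)(C)C)c1ccc(O[Si](C(C)C)(C(C)C)C(C)C)c(OC)c1 | intermediate
5 | (R)-2-[3-methoxy-4-(triisopropylsilyloxy)phenyl]-2,3-dihydro-4H-pyran-4-one | O=C1C[C@H](c2ccc(O[Si](C(C)C)(C(C)C)C(C)C)c(OC)c2)OC=C1 | intermediate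
6 | lithium alkoxide of (2R,3S)-3-(hydroxymethyl)-2-[3-methoxy-4-(triisopropylsilyloxy)phenyl]-2,3-dihydro-4H-pyran-4-one (not isolated) | O=C1C=CO[C@@H](c2ccc(O[Si](C(C)C)(C(C)C)C(C)C)c(OC)c2)[C@@H]1CO[Li] | intermediate
7 | (2R,3S)-2-[3-methoxy-4-(triisopropylsilyloxy)phenyl]-3-[(triethylsilyloxy)methyl]-2,3-dihydro-4H-pyran-4-one (aryl and silyloxymethyl trans) | O=C1C=CO[C@@H](c2ccc(O[Si](C(C)C)(C(C)C)C(C)C)c(OC)c2)[C@@H]1CO[Si](CC)(CC)CC | intermediate
8 | lithium enolate (C4–C5) of the tetrahydropyran-4-one from conjugate reduction of 7 (not isolated) | [Li]OC1=CCO[C@@H](c2ccc(O[Si](C(C)C)(C(C)C)C(C)C)c(OC)c2)[C@@H]1CO[Si](CC)(CC)CC | intermediate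
9 | (2R,3S)-2-[3-methoxy-4-(triisopropylsilyloxy)phenyl]-3-[(triethylsilyloxy)methyl]-5-(trifluoroacetyl)tetrahydro-4H-pyran-4-one, C5 enolised (not isolated) | O=C1C(C(=O)C(F)(F)F)CO[C@@H](c2ccc(O[Si](C(C)C)(C(C)C)C(C)C)c(OC)c2)[C@@H]1CO[Si](CC)(CC)CC | intermediate
10 | (2R,3S)-5-diazo-2-[3-methoxy-4-(triisopropylsilyloxy)phenyl]-3-[(triethylsilyloxy)methyl]tetrahydro-4H-pyran-4-one | O=C1C(=[N+]=[N-])CO[C@@H](c2ccc(O[Si](C(C)C)(C(C)C)C(C)C)c(OC)c2)[C@@H]1CO[Si](CC)(CC)CC | intermediate
11 | (2R,3S)-5-diazo-3-(hydroxymethyl)-2-[3-methoxy-4-(triisopropylsilyloxy)phenyl]tetrahydro-4H-pyran-4-one | O=C1C(=[N+]=[N-])CO[C@@H](c2ccc(O[Si](C(C)C)(C(C)C)C(C)C)c(OC)c2)[C@@H]1CO | intermediate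
12 | (2R,3S)-3-(hydroxymethyl)-2-[3-methoxy-4-(triisopropylsilyloxy)phenyl]-4-(oxomethylidene)tetrahydrofuran, the ketene (not isolated) | O=C=C1CO[C@@H](c2ccc(O[Si](C(C)C)(C(C)C)C(C)C)c(OC)c2)[C@@H]1CO | intermediate
13 | (3aS,4R,6aS)-4-[3-methoxy-4-(triisopropylsilyloxy)phenyl]tetrahydro-1H,3H-furo[3,4-c]furan-1-one (cis-fused, aryl exo) | O=C1OC[C@@H]2[C@H]1CO[C@H]2c1ccc(O[Si](C(C)C)(C(C)C)C(C)C)c(OC)c1 | intermediate
14 | (1RS,3aS,4R,6aS)-4-[3-methoxy-4-(triisopropylsilyloxy)phenyl]tetrahydro-1H,3H-furo[3,4-c]furan-1-ol (anomeric mixture) | OC1OC[C@@H]2[C@H]1CO[C@H]2c1ccc(O[Si](C(C)C)(C(C)C)C(C)C)c(OC)c1 | intermediate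
15 | 4-bromo-2-methoxyphenol | COc1cc(Br)ccc1O | starting material
16 | 4-bromo-2-methoxy-1-(3-methylbut-2-enyloxy)benzene | COc1cc(Br)ccc1OCC=C(C)C | intermediate
17 | [3-methoxy-4-(3-methylbut-2-enyloxy)phenyl]magnesium bromide (not isolated) | COc1cc([Mg]Br)ccc1OCC=C(C)C | intermediate
18 | (2R,3S,4S)-4-{(RS)-hydroxy[3-methoxy-4-(3-methylbut-2-enyloxy)phenyl]methyl}-3-(hydroxymethyl)-2-[3-methoxy-4-(triisopropylsilyloxy)phenyl]tetrahydrofuran (carbinol epimers) | OC[C@@H]1[C@H](C(O)c2ccc(OCC=C(C)C)c(OC)c2)CO[C@H]1c1ccc(O[Si](C(C)C)(C(C)C)C(C)C)c(OC)c1 | intermediate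
19 | (1R,3aS,4R,6aS)-1-[3-methoxy-4-(triisopropylsilyloxy)phenyl]-4-[3-methoxy-4-(3-methylbut-2-enyloxy)phenyl]tetrahydro-1H,3H-furo[3,4-c]furan (both aryl groups exo) | COc1cc([C@@H]2OC[C@@H]3[C@H]2CO[C@H]3c2ccc(OCC=C(C)C)c(OC)c2)ccc1O[Si](C(C)C)(C(C)C)C(C)C | intermediate
20 | 4-{(1R,3aS,4R,6aS)-4-[3-methoxy-4-(3-methylbut-2-enyloxy)phenyl]tetrahydro-1H,3H-furo[3,4-c]furan-1-yl}-2-methoxyphenol | COc1cc([C@@H]2OC[C@@H]3[C@H]2CO[C@H]3c2ccc(OCC=C(C)C)c(OC)c2)ccc1O | target

**Step count and risks**
Total step count: 11. Longest linear sequence: 10 steps (steps 1–7 and 9–11, from vanillin); step 8 is a one-step side branch.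

Steps most likely to fail:

1. Step 6. The excited diazo ketone may leak into a carbene pathway (1,2-hydride shift from the adjacent OCH2 group back to the enone, or O–H insertion), or the pendant hydroxyl may capture the ketene too slowly, so that oligomeric esters form. The fallback sets out from compound 10 and returns at compound 13. The silyl-protected diazo ketone 10 is irradiated (365 nm) in methanol, so that the solvent captures the ketene and gives methyl (3RS,4S,5R)-5-[3-methoxy-4-(triisopropylsilyloxy)phenyl]-4-[(triethylsilyloxy)methyl]tetrahydrofuran-3-carboxylate F1 as a mixture at the ester carbon. Pyridinium tosylate in methanol then frees the alcohol to give methyl (3RS,4S,5R)-4-(hydroxymethyl)-5-[3-methoxy-4-(triisopropylsilyloxy)phenyl]tetrahydrofuran-3-carboxylate F2. Catalytic DBU in toluene epimerises the ester α-carbon and drains the cis isomer into lactone 13.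

2. Step 10. Closure onto the benzylic cation may show poor exo/endo selectivity at C4, may become reversible (which would also open the C1 ether and erode C1), may be intercepted by Friedel–Crafts attack of the other aryl ring, or may cost the prenyl ether. The fallback sets out from compound 14 and returns at compound 19, forming the C4–aryl bond instead of the C4–O5 bond in the stereo-determining event. Lactol 14 with benzenesulfinic acid and CaCl2 in CH2Cl2 should give (1RS,3aS,4R,6aS)-4-[3-methoxy-4-(triisopropylsilyloxy)phenyl]-1-(phenylsulfonyl)tetrahydro-1H,3H-furo[3,4-c]furan F3. The Grignard reagent 17 is transmetalated with ZnBr2 to [3-methoxy-4-(3-methylbut-2-enyloxy)phenyl]zinc bromide F4, which displaces sulfinate from F3 in THF at rt through the bicyclic oxocarbenium ion. Attack on the convex face should place the aryl group exo and deliver 19 directly, without acid.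

3. Step 4. The hydride may add 1,2 to the vinylogous ester, or the borane-associated enolate may be acylated sluggishly or on oxygen, so that diazo transfer is incomplete or misdirected. The fallback sets out from compound 7 and returns at compound 10. The conjugate reduction is quenched with aq NH4Cl and (2R,3S)-2-[3-methoxy-4-(triisopropylsilyloxy)phenyl]-3-[(triethylsilyloxy)methyl]tetrahydro-4H-pyran-4-one F5 is isolated. Kinetic deprotonation with LiN(SiMe3)2 at −78 °C occurs at the unsubstituted C5 methylene and not at the substituted C3 methine; trifluoroacetylation with CF3CO2CH2CF3 then gives 9, and MsN3/Et3N gives 10.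

**Further compounds**
F1 | step 6 | methyl (3RS,4S,5R)-5-[3-methoxy-4-(triisopropylsilyloxy)phenyl]-4-[(triethylsilyloxy)methyl]tetrahydrofuran-3-carboxylate | COC(=O)C1CO[C@@H](c2ccc(O[Si](C(C)C)(C(C)C)C(C)C)c(OC)c2)[C@@H]1CO[Si](CC)(CC)CC
F2 | step 6 | methyl (3RS,4S,5R)-4-(hydroxymethyl)-5-[3-methoxy-4-(triisopropylsilyloxy)phenyl]tetrahydrofuran-3-carboxylate | COC(=O)C1CO[C@@H](c2ccc(O[Si](C(C)C)(C(C)C)C(C)C)c(OC)c2)[C@@H]1CO
F3 | step 10 | (1RS,3aS,4R,6aS)-4-[3-methoxy-4-(triisopropylsilyloxy)phenyl]-1-(phenylsulfonyl)tetrahydro-1H,3H-furo[3,4-c]furan | O=S(=O)(c1ccccc1)C1OC[C@@H]2[C@H]1CO[C@H]2c1ccc(O[Si](C(C)C)(C(C)C)C(C)C)c(OC)c1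
F4 | step 10 | [3-methoxy-4-(3-methylbut-2-enyloxy)phenyl]zinc bromide | COc1cc([Zn]Br)ccc1OCC=C(C)C
F5 | step 4 | (2R,3S)-2-[3-methoxy-4-(triisopropylsilyloxy)phenyl]-3-[(triethylsilyloxy)methyl]tetrahydro-4H-pyran-4-one | O=C1CCO[C@@H](c2ccc(O[Si](C(C)C)(C(C)C)C(C)C)c(OC)c2)[C@@H]1CO[Si](CC)(CC)CC
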